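The plan disconnects C2–C3 of ring F, the pyran of the lower afzelechin unit. C2 carries ring oxygen O1 and aryl ring E, so it enters as the carbonyl carbon of a 4-(benzyloxy)benzoate on the O1 phenol of ring D; C3 is the inner vinyl carbon of an allyl group set ortho to that oxygen by Claisen rearrangement. One titanium-alkylidene carbonyl–olefin metathesis then closes ring F as a flav-2-ene, and syn-hydroboration of the new C2=C3 bond sets both stereocentres trans. A fisetinidol C4 cation, made from a chalcone epoxide, is finally joined to C8, and hydrogenolysis frees the phenols.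

Key step: step 4

Remark: rings are lettered A (benzo), C (pyran), B (catechol) in the upper fisetinidol unit and D (benzo), F (pyran), E (4-hydroxyphenyl) in the lower afzelechin unit. The target is read as (2R,3S,4S)-fisetinidol-(4α→8)-(2R,3S)-afzelechin, and all phenols are carried as benzyl ethers.

**Lower unit (steps 1–5)**

Step 1
Reactants: 1 3,5-bis(benzyloxy)phenol
Product: 2 1-(allyloxy)-3,5-bis(benzyloxy)benzene
Conditions: allyl bromide, K2CO3, acetone, reflux
Reagents that add atoms: allyl bromide C=CCBr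
Why: Williamson etherification of the phenoxide with an allylic bromide should proceed cleanly on the single free hydroxyl; no stereocentre is formed.

Step 2
Reactants: 2 1-(allyloxy)-3,5-bis(benzyloxy)benzene
Product: 3 2-allyl-3,5-bis(benzyloxy)phenol
Conditions: PhNEt2, 190 °C
Reagents that add atoms: none
Why: The aromatic Claisen rearrangement moves the allyl group to the carbon ortho to the oxygen that becomes O1; the two ortho positions are equivalent by symmetry, so one 2-allylphenol should result.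

Step 3
Reactants: 3 2-allyl-3,5-bis(benzyloxy)phenol; 4 4-(benzyloxy)benzoyl chloride
Product: 5 2-allyl-3,5-bis(benzyloxy)phenyl 4-(benzyloxy)benzoate
Conditions: Et3N, DMAP (cat.), CH2Cl2, 0 °C to rt
Reagents that add atoms: none
Why: DMAP-catalysed acylation of the phenol with the acid chloride installs C2 (as the ester carbonyl) together with ring E on the future O1.

Step 4
Reactants: 5 2-allyl-3,5-bis(benzyloxy)phenyl 4-(benzyloxy)benzoate
Product: 7 5,7-bis(benzyloxy)-2-[4-(benzyloxy)phenyl]-4H-chromene, via titanium alkylidene 6 (not isolated)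
Conditions: TiCl4, TMEDA, Zn, PbCl2 (cat.), CH3CHBr2, THF/CH2Cl2, 0 to 65 °C; K2CO3 work-up, Et3N-deactivated silica
Reagents that add atoms: none
Why: The titanium ethylidene formed from CH3CHBr2, TiCl4, Zn, catalytic PbCl2 and TMEDA should first exchange with the terminal allyl C=C (propene is lost) to give the titanium alkylidene 6 at C3, which adds across the ester C=O to an oxatitanacyclobutane and cycloreverts to the C2=C3 enol ether and a titanium oxo species. The closest known reaction type is the olefinic-ester cyclisation (carbonyl–olefin metathesis) with Takai–Utimoto titanium alkylidenes or with Cp2Ti(CH2)(Cl)AlMe2, used for six- and seven-membered cyclic enol ethers. Ring F is closed as a six-membered 4H-chromene by intramolecular carbonyl olefination, the new C2=C3 bond lying inside the ring. No stereocentre is formed here; both are set on this double bond in step 5. The step needs ring closure to outrun plain ethylidenation of the ester, which is secured by the ethylidene (not methylidene) reagent, by the unhindered monosubstituted alkene and by the ortho relation of the allyl and aroyloxy groups on ring D, which holds the two reacting carbons close together. The electron-rich enol ether is acid-labile, so work-up and chromatography are kept basic.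

Step 5
Reactants: 7 5,7-bis(benzyloxy)-2-[4-(benzyloxy)phenyl]-4H-chromene
Product: 9 (2R,3S)-5,7-bis(benzyloxy)-2-[4-(benzyloxy)phenyl]chroman-3-ol, via flavanyl(isopinocampheyl)borane 8 (not isolated)
Conditions: IpcBH2 [from (1R)-(+)-α-pinene], THF, −25 °C; then NaOH, H2O2, 0 °C to rt
Reagents that add atoms: hydrogen peroxide OO
Why: In this Brown asymmetric hydroboration–oxidation boron adds to C3 (β to O1 and to the aryl group) and hydrogen to C2 from the same face, so oxidation with retention should give the 2,3-trans flavan-3-ol; the face is chosen by the isopinocampheyl group, the (+)-α-pinene-derived reagent being selected by analogy with 1-arylcycloalkenes [(1S,2R)-trans-2-arylcycloalkanol sense, which maps onto (2R,3S)], and any minor enantiomer would be removed after step 11 as a diastereomer.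

**Upper unit (steps 6–10)**

Step 6
Reactants: 10 1-[4-(benzyloxy)-2-hydroxyphenyl]ethanone
Product: 11 1-[4-(benzyloxy)-2-(methoxymethoxy)phenyl]ethanone
Conditions: NaH, MOMCl, DMF, 0 °C to rt
Reagents that add atoms: chloromethyl methyl ether COCCl
Why: O-alkylation of the sodium phenoxide masks the hydroxyl that later becomes O1 of ring C, so that it cannot cyclise during the aldol and epoxidation steps.

Step 7
Reactants: 11 1-[4-(benzyloxy)-2-(methoxymethoxy)phenyl]ethanone; 12 3,4-bis(benzyloxy)benzaldehyde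
Product: 13 (E)-1-[4-(benzyloxy)-2-(methoxymethoxy)phenyl]-3-[3,4-bis(benzyloxy)phenyl]prop-2-en-1-one
Conditions: KOH, EtOH/THF, rt
Reagents that add atoms: none
Why: Claisen–Schmidt aldol condensation of the methyl ketone with the non-enolisable aldehyde should give the thermodynamically favoured (E)-chalcone.

Step 8
Reactants: 13 (E)-chalcone
Product: 14 [4-(benzyloxy)-2-(methoxymethoxy)phenyl]{(2R,3S)-3-[3,4-bis(benzyloxy)phenyl]oxiran-2-yl}methanone
Conditions: poly-L-leucine, urea–H2O2, DBU, THF, rt
Reagents that add atoms: urea–hydrogen peroxide NC(N)=O.OO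
Why: In the Juliá–Colonna epoxidation the helical poly-L-leucine binds the enone and directs the hydroperoxide to one face, which by analogy with chalcone itself should give the trans (αR,βS) epoxide.

Step 9
Reactants: 14 MOM-protected (2R,3S)-epoxy ketone
Product: 16 (2R,3R)-7-(benzyloxy)-2-[3,4-bis(benzyloxy)phenyl]-3-hydroxychroman-4-one, via phenol epoxide 15 (not isolated)
Conditions: conc. HCl, MeOH/THF, 50 °C
Reagents that add atoms: none
Why: Acid cleaves the MOM acetal and the freed phenol opens the activated epoxide at the benzylic β-carbon (6-endo epoxide-opening cyclisation, the standard dihydroflavonol closure); the α-carbon keeps its configuration and becomes C3 (3R), while C2 should settle as the thermodynamically preferred 2,3-trans isomer (2R).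

Step 10
Reactants: 16 (2R,3R)-7-(benzyloxy)-2-[3,4-bis(benzyloxy)phenyl]-3-hydroxychroman-4-one
Product: 17 (2R,3S,4R)-7-(benzyloxy)-2-[3,4-bis(benzyloxy)phenyl]chroman-3,4-diol
Conditions: NaBH4, MeOH/THF, 0 °C
Reagents that add atoms: none
Why: Borohydride reduction of trans-dihydroflavonols should give mainly the 2,3-trans-3,4-trans diol; the C4 configuration is not critical because this centre is ionised in step 11.

**Union and deprotection (steps 11–12)**

Step 11
Reactants: 17 (2R,3S,4R)-flavan-3,4-diol; 9 (2R,3S)-5,7-bis(benzyloxy)-2-[4-(benzyloxy)phenyl]chroman-3-ol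
Product: 18 (2R,3S,4S)-7-(benzyloxy)-2-[3,4-bis(benzyloxy)phenyl]-4-{(2R,3S)-5,7-bis(benzyloxy)-2-[4-(benzyloxy)phenyl]-3-hydroxychroman-8-yl}chroman-3-ol
Conditions: BF3·OEt2 (0.3 equiv), 9 (2.5 equiv), CH2Cl2, −78 to −20 °C
Reagents that add atoms: none
Why: In this biomimetic Friedel–Crafts (proanthocyanidin) coupling the Lewis acid ionises the C4 hydroxyl to a cation stabilised by the para 7-benzyloxy group and O1, and ring D of 9 should attack through C8, the usual site for 5,7-di-O-benzyl flavan-3-ols, anti to the 3-hydroxyl to give the 3,4-trans (4S) linkage.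

Step 12
Reactants: 18 hexa-O-benzyl dimer
Product: 19 (2R,3S,4S)-2-(3,4-dihydroxyphenyl)-4-[(2R,3S)-3,5,7-trihydroxy-2-(4-hydroxyphenyl)chroman-8-yl]chroman-3,7-diol
Conditions: H2 (1 atm), Pd(OH)2/C, THF/MeOH, rt
Reagents that add atoms: none
Why: Catalytic hydrogenolysis should remove all six benzyl ethers without touching the four set stereocentres or the interflavan bond.

**Compound list**

1 | 3,5-bis(benzyloxy)phenol | Oc1cc(OCc2ccccc2)cc(OCc2ccccc2)c1 | starting material
2 | 1-(allyloxy)-3,5-bis(benzyloxy)benzene | C=CCOc1cc(OCc2ccccc2)cc(OCc2ccccc2)c1 | intermediate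
3 | 2-allyl-3,5-bis(benzyloxy)phenol | C=CCc1c(O)cc(OCc2ccccc2)cc1OCc1ccccc1 | intermediate
4 | 4-(benzyloxy)benzoyl chloride | O=C(Cl)c1ccc(OCc2ccccc2)cc1 | starting material
5 | 2-allyl-3,5-bis(benzyloxy)phenyl 4-(benzyloxy)benzoate | C=CCc1c(OC(=O)c2ccc(OCc3ccccc3)cc2)cc(OCc2ccccc2)cc1OCc1ccccc1 | intermediate
6 | titanium alkylidene at C3 of the aryl ester, drawn as its dichloride (TMEDA omitted) | Cl[Ti](Cl)=CCc1c(OC(=O)c2ccc(OCc3ccccc3)cc2)cc(OCc2ccccc2)cc1OCc1ccccc1 | intermediate
7 | 5,7-bis(benzyloxy)-2-[4-(benzyloxy)phenyl]-4H-chromene | C1(c2ccc(OCc3ccccc3)cc2)=CCc2c(OCc3ccccc3)cc(OCc3ccccc3)cc2O1 | intermediate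
8 | [(2S,3S)-flavan-3-yl](isopinocampheyl)borane | C[C@H]1[C@H](B[C@H]3Cc4c(OCc5ccccc5)cc(OCc5ccccc5)cc4O[C@@H]3c3ccc(OCc4ccccc4)cc3)C[C@@H]2C[C@H]1C2(C)C | intermediate
9 | (2R,3S)-5,7-bis(benzyloxy)-2-[4-(benzyloxy)phenyl]chroman-3-ol (tri-O-benzylafzelechin) | c1ccc(COc2ccc([C@H]3Oc4cc(OCc5ccccc5)cc(OCc5ccccc5)c4C[C@@H]3O)cc2)cc1 | intermediate
10 | 1-[4-(benzyloxy)-2-hydroxyphenyl]ethanone | CC(=O)c1ccc(OCc2ccccc2)cc1O | starting material
11 | 1-[4-(benzyloxy)-2-(methoxymethoxy)phenyl]ethanone | CC(=O)c1ccc(OCc2ccccc2)cc1OCOC | intermediate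
12 | 3,4-bis(benzyloxy)benzaldehyde | O=Cc1ccc(OCc2ccccc2)c(OCc2ccccc2)c1 | starting material
13 | (E)-1-[4-(benzyloxy)-2-(methoxymethoxy)phenyl]-3-[3,4-bis(benzyloxy)phenyl]prop-2-en-1-one | COCOc1cc(OCc2ccccc2)ccc1C(=O)/C=C/c1ccc(OCc2ccccc2)c(OCc2ccccc2)c1 | intermediate
14 | [4-(benzyloxy)-2-(methoxymethoxy)phenyl]{(2R,3S)-3-[3,4-bis(benzyloxy)phenyl]oxiran-2-yl}methanone | COCOc1cc(OCc2ccccc2)ccc1C(=O)[C@@H]1O[C@H]1c1ccc(OCc2ccccc2)c(OCc2ccccc2)c1 | intermediate
15 | [4-(benzyloxy)-2-hydroxyphenyl]{(2R,3S)-3-[3,4-bis(benzyloxy)phenyl]oxiran-2-yl}methanone | Oc1cc(OCc2ccccc2)ccc1C(=O)[C@@H]1O[C@H]1c1ccc(OCc2ccccc2)c(OCc2ccccc2)c1 | intermediate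
16 | (2R,3R)-7-(benzyloxy)-2-[3,4-bis(benzyloxy)phenyl]-3-hydroxychroman-4-one (tri-O-benzylfustin) | O=C1c2ccc(OCc3ccccc3)cc2O[C@H](c2ccc(OCc3ccccc3)c(OCc3ccccc3)c2)[C@H]1O | intermediate
17 | (2R,3S,4R)-7-(benzyloxy)-2-[3,4-bis(benzyloxy)phenyl]chroman-3,4-diol | O[C@@H]1c2ccc(OCc3ccccc3)cc2O[C@H](c2ccc(OCc3ccccc3)c(OCc3ccccc3)c2)[C@H]1O | intermediate
18 | hexa-O-benzyl (2R,3S,4S)-fisetinidol-(4α→8)-(2R,3S)-afzelechin | c1ccccc1COc1ccc([C@H]2Oc3c(c(OCc4ccccc4)cc(OCc4ccccc4)c3[C@@H]3c4ccc(OCc5ccccc5)cc4O[C@H](c4ccc(OCc5ccccc5)c(OCc5ccccc5)c4)[C@H]3O)C[C@@H]2O)cc1 | intermediate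
19 | (2R,3S,4S)-2-(3,4-dihydroxyphenyl)-4-[(2R,3S)-3,5,7-trihydroxy-2-(4-hydroxyphenyl)chroman-8-yl]chroman-3,7-diol | Oc1ccc([C@H]2Oc3c(c(O)cc(O)c3[C@@H]3c4ccc(O)cc4O[C@H](c4ccc(O)c(O)c4)[C@H]3O)C[C@@H]2O)cc1 | target

Total step count: 12
Longest linear sequence: 7 steps (steps 6–12; the branch through steps 1–5, 11 and 12 is equally long)

**Steps most likely to fail**

1. Step 4. The titanium ethylidene may olefinate the ester carbonyl before it has exchanged with the allyl group, stopping at an acyclic enol ether; the allyl double bond may also migrate into conjugation, or the product may hydrolyse on acidic contact. The fallback sets out from 5 and separates the two events. Methylenation of the ester with Cp2TiMe2 (toluene, 70 °C) should give 2-allyl-3,5-bis(benzyloxy)phenyl 1-[4-(benzyloxy)phenyl]vinyl ether F1. Ring-closing olefin metathesis of this diene with the second-generation Grubbs catalyst (toluene, 70 °C) then closes the same C2=C3 bond with loss of ethylene and comes back to the route at 7.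

2. Step 5. The isopinocampheyl group may discriminate poorly between the faces of the aryl enol ether, or the β-aryloxyborane may eliminate with opening of ring F. The fallback sets out from 7 and uses resolution instead of reagent control. Hydroboration with BH3·SMe2 and oxidation (NaOH, H2O2) should give the racemic trans-flavan-3-ol F2. Acylation with (1S)-camphanic chloride (pyridine, DMAP) gives the camphanate of the (2R,3S) enantiomer F3 and the diastereomeric camphanate of the (2S,3R) enantiomer F4, which are separated by chromatography or crystallisation. Methanolysis of F3 (K2CO3, MeOH/THF) comes back to the route at 9.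

3. Step 11. The C4 cation may be attacked from the face syn to the 3-hydroxyl (3,4-cis linkage) or through C6 of ring D, or the product may be alkylated again to oligomers. The fallback sets out from 17 and adds neighbouring-group control. Acetylation (Ac2O, pyridine, DMAP) gives (2R,3R,4R)-7-(benzyloxy)-2-[3,4-bis(benzyloxy)phenyl]chromane-3,4-diyl diacetate F5. Ionisation of its C4 acetate with BF3·OEt2 at −78 °C in the presence of excess 9 lets the 3-acetoxy group bridge C4 as a dioxolenium ion on its own face, so ring D can only enter anti; this should give the 3-O-acetyl hexa-O-benzyl dimer F6. Methanolysis (K2CO3, MeOH/THF) comes back to the route at 18.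

**Further compounds**

F1 | step 4 | 2-allyl-3,5-bis(benzyloxy)phenyl 1-[4-(benzyloxy)phenyl]vinyl ether | C=CCc1c(OC(=C)c2ccc(OCc3ccccc3)cc2)cc(OCc2ccccc2)cc1OCc1ccccc1
F2 | step 5 | racemic trans-5,7-bis(benzyloxy)-2-[4-(benzyloxy)phenyl]chroman-3-ol | c1ccc(COc2ccc([C@H]3Oc4cc(OCc5ccccc5)cc(OCc5ccccc5)c4C[C@@H]3O)cc2)cc1.c1ccc(COc2ccc([C@@H]3Oc4cc(OCc5ccccc5)cc(OCc5ccccc5)c4C[C@H]3O)cc2)cc1
F3 | step 5 | (2R,3S)-5,7-bis(benzyloxy)-2-[4-(benzyloxy)phenyl]chroman-3-yl (1S)-camphanate | CC1(C)[C@@]2(C)CC[C@]1(C(=O)O[C@H]3Cc4c(OCc5ccccc5)cc(OCc5ccccc5)cc4O[C@@H]3c3ccc(OCc4ccccc4)cc3)OC2=O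
F4 | step 5 | (2S,3R)-5,7-bis(benzyloxy)-2-[4-(benzyloxy)phenyl]chroman-3-yl (1S)-camphanate | CC1(C)[C@@]2(C)CC[C@]1(C(=O)O[C@@H]3Cc4c(OCc5ccccc5)cc(OCc5ccccc5)cc4O[C@H]3c3ccc(OCc4ccccc4)cc3)OC2=O
F5 | step 11 | (2R,3R,4R)-7-(benzyloxy)-2-[3,4-bis(benzyloxy)phenyl]chromane-3,4-diyl diacetate | CC(=O)O[C@@H]1c2ccc(OCc3ccccc3)cc2O[C@H](c2ccc(OCc3ccccc3)c(OCc3ccccc3)c2)[C@H]1OC(C)=O
F6 | step 11 | 3-O-acetyl derivative (upper unit) of hexa-O-benzyl dimer 18 | c1ccccc1COc1ccc([C@H]2Oc3c(c(OCc4ccccc4)cc(OCc4ccccc4)c3[C@@H]3c4ccc(OCc5ccccc5)cc4O[C@H](c4ccc(OCc5ccccc5)c(OCc5ccccc5)c4)[C@H]3OC(C)=O)C[C@@H]2O)cc1
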